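The target, 1-(3,5-dihydroxyphenyl)henicosan-2-one, has one benzene ring, numbered Ar1 (side chain), Ar3 and Ar5 (OH). The enabling feature is that Ar1, Ar3 and Ar5 are mutually meta: the Ar3 oxygen can start as a cyclobutenone carbonyl, the Ar5 oxygen as the donor of an ynol ether, and Ar1 as C3 of the four-membered ring.
Retrosynthesis: after unmasking the phenols and the C2 ketone, the arene is cut at Ar3–Ar4 and Ar5–Ar6 (3-substituted cyclobutenone + ethoxyacetylene). The cyclobutenone is cut at Ar1–Ar2 and at its carbonyl–CH bond (dichloroketene + terminal alkyne), and the side chain at C1–C2 (propargyl unit + icosanal).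
Forward: the C23 chain is joined first, the four-membered ring is built on its alkyne, the benzene ring arises in the benzannulation, and the ketone and phenols are released last.
Stereochemistry: the target is achiral; the side-chain carbinol is made and carried as a racemate and disappears on oxidation.

Key step: step 6

Assumption: ethoxyacetylene is used as its commercial hexane solution; compounds with the protected or free carbinol are racemic throughout.

Step 1
Reactants: 1 icosan-1-ol
Product: 2 icosanal
Conditions: TEMPO (cat.), PhI(OAc)2, CH2Cl2, rt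
Reagents that add atoms: none
Why: TEMPO-catalysed oxidation with PhI(OAc)2 as terminal oxidant (oxoammonium oxidation) converts an unhindered primary alcohol into the aldehyde without over-oxidation when water is absent, and the substrate has no other reactive group.

Step 2
Reactants: 2 icosanal; 3 propargyl bromide
Product: 5 rac-tricos-1-yn-4-ol, via allenylzinc bromide 4 (not isolated)
Conditions: Zn dust (activated), THF, 0 °C to rt; then 1 M HCl
Reagents that add atoms: none
Why: Zinc inserts into 3 to give allenylzinc bromide 4, which adds to the aldehyde with allylic transposition through a cyclic SE2' transition state (Barbier propargylation), so the homopropargylic carbinol should dominate over the allenic isomer; the new carbinol centre forms without control as a racemate, which suffices because it later becomes the ketone.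

Step 3
Reactants: 5 rac-tricos-1-yn-4-ol
Product: 6 rac-tert-butyl(dimethyl)(tricos-1-yn-4-yloxy)silane
Conditions: TBSCl, imidazole, CH2Cl2/DMF, rt
Reagents that add atoms: tert-butyldimethylsilyl chloride, CC(C)(C)[Si](C)(C)Cl
Why: Imidazole-promoted silylation of a secondary alcohol is routine, and the TBS ether keeps the hydroxyl from acylating the ketenes of steps 4 and 6 while tolerating zinc/acetic acid and heat.

Step 4
Reactants: 6 rac-tert-butyl(dimethyl)(tricos-1-yn-4-yloxy)silane; 7 trichloroacetyl chloride
Product: 9 rac-4,4-dichloro-3-[2-(tert-butyldimethylsilyloxy)henicosyl]cyclobut-2-en-1-one, via dichloroketene 8 (not isolated)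
Conditions: Zn(Cu) couple, Et2O/DME, rt, slow addition of 7
Reagents that add atoms: none
Why: Zinc dechlorinates 7 to dichloroketene 8, which undergoes the known [2+2] cycloaddition with a terminal alkyne, the alkyne CH carbon bonding to the ketene carbonyl carbon so that CCl2 ends next to the substituted ring carbon, while DME ties up the ZnCl2 that could otherwise attack the silyl ether.

Step 5
Reactants: 9 rac-4,4-dichloro-3-[2-(tert-butyldimethylsilyloxy)henicosyl]cyclobut-2-en-1-one
Product: 10 rac-3-[2-(tert-butyldimethylsilyloxy)henicosyl]cyclobut-2-en-1-one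
Conditions: Zn dust, AcOH, TMEDA, EtOH/THF, 0 °C to rt
Reagents that add atoms: none
Why: Zinc in TMEDA-buffered acetic acid removes both chlorines alpha to the carbonyl (reductive dehalogenation of an alpha,alpha-dichloro ketone, the standard route to 3-alkylcyclobutenones) under conditions too mild to reduce the enone or cleave the silyl ether.

Step 6
Reactants: 10 rac-3-[2-(tert-butyldimethylsilyloxy)henicosyl]cyclobut-2-en-1-one; 11 ethoxyacetylene
Product: 16 rac-3-ethoxy-5-[2-(tert-butyldimethylsilyloxy)henicosyl]phenol, via vinylketene 12 (not isolated), via 4-alkenyl-3-ethoxycyclobutenone 13 (not isolated), via dienylketene 14 (not isolated), via cyclohexa-2,4-dienone 15 (not isolated)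
Conditions: 11 (3 equiv, hexane solution), toluene, sealed tube, 80 °C
Reagents that add atoms: none
Why: Thermal conrotatory 4π opening of 10 breaks its C1–C4 bond to give vinylketene 12, whose carbonyl carbon is attacked by the unsubstituted, nucleophilic carbon of the ynol ether in a [2+2] cycloaddition that forms Ar3–Ar4 and Ar5–Ar6 and gives 13. A second 4π opening of 13 gives dienylketene 14, and a thermal disrotatory 6π electrocyclisation closes the six-membered ring by re-forming the Ar2–Ar3 bond, after which dienone 15 tautomerises to the phenol. This is the Danheiser benzannulation, established for 3-alkylcyclobutenones and alkoxyalkynes. No lasting stereocentre is created, since the sp3 ring carbon of 13 is lost on ring opening and the remote carbinol stays racemic. The step needs regiocontrol in the [2+2] event, which the donor oxygen secures by polarising the alkyne so that only its CH terminus bonds to the ketene carbonyl carbon, placing OEt meta to the new OH with the side chain meta to both. It also needs the vinylketene to be trapped by the alkyne and not by the product phenol or by itself, which the excess of 11 provides, while 80 °C stays below the temperature at which ethoxyacetylene fragments to ketene and ethylene.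

Step 7
Reactants: 16 rac-3-ethoxy-5-[2-(tert-butyldimethylsilyloxy)henicosyl]phenol
Product: 17 rac-tert-butyl{[1-(3,5-diethoxyphenyl)henicosan-2-yl]oxy}dimethylsilane
Conditions: EtI, K2CO3, DMF, 50 °C
Reagents that add atoms: iodoethane, CCI
Why: Williamson etherification of the phenoxide caps the free phenol, which would otherwise be at risk in the oxidation of step 9, and gives a symmetrical diethyl resorcinol ether so that one reagent can later free both oxygens.

Step 8
Reactants: 17 rac-tert-butyl{[1-(3,5-diethoxyphenyl)henicosan-2-yl]oxy}dimethylsilane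
Product: 18 rac-1-(3,5-diethoxyphenyl)henicosan-2-ol
Conditions: TBAF, THF, rt; aqueous work-up
Reagents that add atoms: none
Why: Fluoride-induced cleavage of the Si–O bond (TBAF desilylation) frees the secondary alcohol without affecting the aryl ethyl ethers.

Step 9
Reactants: 18 rac-1-(3,5-diethoxyphenyl)henicosan-2-ol
Product: 19 1-(3,5-diethoxyphenyl)henicosan-2-one
Conditions: DMP, CH2Cl2, 0 °C to rt
Reagents that add atoms: none
Why: Dess–Martin oxidation turns the secondary carbinol into the ketone under mild, non-basic conditions that leave the dialkoxyarene alone, and it removes the only stereocentre.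

Step 10
Reactants: 19 1-(3,5-diethoxyphenyl)henicosan-2-one
Product: 20 1-(3,5-dihydroxyphenyl)henicosan-2-one
Conditions: BBr3 (4 equiv), CH2Cl2, −78 °C to rt; then H2O
Reagents that add atoms: none
Why: BBr3 complexes each aryl ether oxygen and bromide displaces the ethyl group (Lewis-acid ether dealkylation), a cleavage that tolerates benzyl ketones at low temperature, and hydrolysis of the B–O bonds on work-up releases the resorcinol.

Compound list
1 | icosan-1-ol | CCCCCCCCCCCCCCCCCCCCO | starting material
2 | icosanal | CCCCCCCCCCCCCCCCCCCC=O | intermediate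
3 | propargyl bromide (3-bromoprop-1-yne) | C#CCBr | starting material
4 | allenylzinc bromide (propa-1,2-dienylzinc bromide; not isolated) | C=C=C[Zn]Br | intermediate
5 | rac-tricos-1-yn-4-ol | CCCCCCCCCCCCCCCCCCCC(O)CC#C | intermediate
6 | rac-tert-butyl(dimethyl)(tricos-1-yn-4-yloxy)silane | CCCCCCCCCCCCCCCCCCCC(CC#C)O[Si](C)(C)C(C)(C)C | intermediate
7 | trichloroacetyl chloride | ClC(Cl)(Cl)C(=O)Cl | starting material
8 | dichloroketene (not isolated) | ClC(Cl)=C=O | intermediate
9 | rac-4,4-dichloro-3-[2-(tert-butyldimethylsilyloxy)henicosyl]cyclobut-2-en-1-one | CCCCCCCCCCCCCCCCCCCC(CC1=CC(=O)C1(Cl)Cl)O[Si](C)(C)C(C)(C)C | intermediate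
10 | rac-3-[2-(tert-butyldimethylsilyloxy)henicosyl]cyclobut-2-en-1-one | CCCCCCCCCCCCCCCCCCCC(CC1=CC(=O)C1)O[Si](C)(C)C(C)(C)C | intermediate
11 | ethoxyacetylene (ethoxyethyne) | C#COCC | starting material
12 | vinylketene, rac-5-(tert-butyldimethylsilyloxy)-3-methylidenetetracos-1-en-1-one (not isolated) | CCCCCCCCCCCCCCCCCCCC(CC(=C)C=C=O)O[Si](C)(C)C(C)(C)C | intermediate
13 | 3-ethoxy-4-[4-(tert-butyldimethylsilyloxy)tricos-1-en-2-yl]cyclobut-2-en-1-one, racemic mixture of diastereomers (not isolated) | CCOC1=CC(=O)C1C(=C)CC(CCCCCCCCCCCCCCCCCCC)O[Si](C)(C)C(C)(C)C | intermediate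
14 | dienylketene, rac-(3E)-7-(tert-butyldimethylsilyloxy)-3-ethoxy-5-methylidenehexacosa-1,3-dien-1-one (not isolated) | O=C=C/C(OCC)=C\C(=C)CC(CCCCCCCCCCCCCCCCCCC)O[Si](C)(C)C(C)(C)C | intermediate
15 | rac-3-ethoxy-5-[2-(tert-butyldimethylsilyloxy)henicosyl]cyclohexa-2,4-dien-1-one (not isolated) | CCCCCCCCCCCCCCCCCCCC(CC1=CC(OCC)=CC(=O)C1)O[Si](C)(C)C(C)(C)C | intermediate
16 | rac-3-ethoxy-5-[2-(tert-butyldimethylsilyloxy)henicosyl]phenol | CCCCCCCCCCCCCCCCCCCC(Cc1cc(O)cc(OCC)c1)O[Si](C)(C)C(C)(C)C | intermediate
17 | rac-tert-butyl{[1-(3,5-diethoxyphenyl)henicosan-2-yl]oxy}dimethylsilane | CCCCCCCCCCCCCCCCCCCC(Cc1cc(OCC)cc(OCC)c1)O[Si](C)(C)C(C)(C)C | intermediate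
18 | rac-1-(3,5-diethoxyphenyl)henicosan-2-ol | CCCCCCCCCCCCCCCCCCCC(O)Cc1cc(OCC)cc(OCC)c1 | intermediate
19 | 1-(3,5-diethoxyphenyl)henicosan-2-one | CCCCCCCCCCCCCCCCCCCC(=O)Cc1cc(OCC)cc(OCC)c1 | intermediate
20 | 1-(3,5-dihydroxyphenyl)henicosan-2-one | CCCCCCCCCCCCCCCCCCCC(=O)Cc1cc(O)cc(O)c1 | target

Total step count: 10
Longest linear sequence: 10 steps, from icosan-1-ol 1 to 20; compounds 3, 7 and 11 enter as purchased two- and three-carbon units.

Steps most likely to fail

Step 6. The vinylketene may be intercepted by the phenol already formed or by a second ketene molecule faster than by the alkyne, and the ynol ether may fragment thermally before it is consumed. The fallback gives up the benzannulation and joins a ready-made arene to the chain. It sets out from icosanal 2: 3,5-dimethoxybenzylmagnesium chloride F1 (from commercial 3,5-dimethoxybenzyl chloride, COc1cc(CCl)cc(OC)c1, and Mg in THF at 0 °C) is added to 2, with a dilute HCl quench, to give rac-1-(3,5-dimethoxyphenyl)henicosan-2-ol F2. Dess–Martin oxidation then gives 1-(3,5-dimethoxyphenyl)henicosan-2-one F3, and BBr3 in CH2Cl2 cleaves both methyl ethers, so the fallback comes back to the route at 20.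

Step 4. Ketene oligomerisation may outrun cycloaddition to the unactivated alkyne, and the ZnCl2 released may strip the silyl ether. The fallback replaces the ketene by a keteniminium ion and sets out from 6. N,N-dimethylketeniminium triflate F4, generated from N,N-dimethylacetamide, Tf2O and 2,4,6-collidine in refluxing 1,2-dichloroethane, should add to the alkyne with the same regiochemistry to give the cyclobuteniminium triflate F5. Hydrolysis with aqueous NaHCO3 then gives the cyclobutenone directly, so the fallback comes back to the route at 10 and makes step 5 unnecessary.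

Step 10. Lewis-acid-driven enolisation and self-condensation of the benzyl ketone may compete, or the cleavage may stall after the first O–ethyl bond. The fallback ends in a neutral hydrogenolysis instead and is costly, because it also sets out from icosanal 2. 3,5-Bis(benzyloxy)benzylmagnesium chloride F6 (from 3,5-bis(benzyloxy)benzyl chloride, ClCc1cc(OCc2ccccc2)cc(OCc2ccccc2)c1, and Mg in THF) is added to 2, with a dilute HCl quench, to give rac-1-[3,5-bis(benzyloxy)phenyl]henicosan-2-ol F7. Dess–Martin oxidation gives 1-[3,5-bis(benzyloxy)phenyl]henicosan-2-one F8, and H2 over Pd/C (palladium on carbon) in EtOAc removes both benzyl groups without touching the ketone, so the fallback comes back to the route at 20.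

Further compounds
F1 | step 6 | 3,5-dimethoxybenzylmagnesium chloride | COc1cc(C[Mg]Cl)cc(OC)c1
F2 | step 6 | rac-1-(3,5-dimethoxyphenyl)henicosan-2-ol | CCCCCCCCCCCCCCCCCCCC(O)Cc1cc(OC)cc(OC)c1
F3 | step 6 | 1-(3,5-dimethoxyphenyl)henicosan-2-one | CCCCCCCCCCCCCCCCCCCC(=O)Cc1cc(OC)cc(OC)c1
F4 | step 4 | N,N-dimethylketeniminium triflate | C=C=[N+](C)C.[O-]S(=O)(=O)C(F)(F)F
F5 | step 4 | rac-N-{3-[2-(tert-butyldimethylsilyloxy)henicosyl]cyclobut-2-en-1-ylidene}-N-methylmethanaminium triflate | CCCCCCCCCCCCCCCCCCCC(CC1=CC(=[N+](C)C)C1)O[Si](C)(C)C(C)(C)C.[O-]S(=O)(=O)C(F)(F)F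
F6 | step 10 | 3,5-bis(benzyloxy)benzylmagnesium chloride | Cl[Mg]Cc1cc(OCc2ccccc2)cc(OCc2ccccc2)c1
F7 | step 10 | rac-1-[3,5-bis(benzyloxy)phenyl]henicosan-2-ol | CCCCCCCCCCCCCCCCCCCC(O)Cc1cc(OCc2ccccc2)cc(OCc2ccccc2)c1
F8 | step 10 | 1-[3,5-bis(benzyloxy)phenyl]henicosan-2-one | CCCCCCCCCCCCCCCCCCCC(=O)Cc1cc(OCc2ccccc2)cc(OCc2ccccc2)c1
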